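**Retrosynthetic overview**

1. Numbering: ring A = azepane N4/C5–C9/C9a; ring B = pyrrolidine N4/C3/C2/C1/C9a; ring C = cyclohexane C1/C9a/C9/C10(Et)/C11(O)/C12; ring D = lactone C11–O–C14(=O)–C13(Me)–C12; side lactone C18–C21 on C3.
2. Target ⇐ tertiary amine (N-oxidation) ⇐ C3 thioester + zinc homoenolate (C18–C19 acyl coupling, Felkin–Anh reduction closes the side lactone); ring D ⇐ C11 silyl enol ether (pyruvate aldol at C12, reduction/lactonization, dehydration, hydrogenation sets C13).
3. Key disconnection: rings B and C together by one intramolecular Diels–Alder reaction forming C9–C10 and C1–C9a, leaving a monocyclic ring A enamide lactam with a single stereocentre (C3, from L-allylglycine).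
4. Enabling feature: the C11 oxygen marks ring C as the adduct of a 2-silyloxy diene C10=C11–C12=C1; its C9–C9a edge is shared with ring A next to N4 (an endocyclic enamide as dienophile); C1 and C9a are bridged by C2–C3–N4 of ring B, so the dienophile nitrogen ends a three-atom tether that carries the C3 stereocentre.
5. Ring order: A (steps 1–3) → B + C (step 6) → D (steps 7–10) → side lactone (steps 13–15) → N-oxide (step 16).

Key step: step 6

Assumption: peracid oxidation of the tertiary amine is taken to occur at the nitrogen lone pair of the trans-fused A/B invertomer, anti to the C3 lactonyl group, which is the nitrogen configuration written in the target.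
Remark: compounds 1, 2, 7, 11 and 22 are taken as commercial; C3 (from 1) and C20 (from 22) are the only stereocentres bought.

**Step 1**
Reactants: 1 L-allylglycine methyl ester hydrochloride; 2 6-hydroxyhexanoic acid
Product: 3 methyl (S)-2-(6-hydroxyhexanamido)pent-4-enoate
Conditions: EDC·HCl, HOBt, i-Pr2NEt, CH2Cl2, 0 °C to rt
Reagents that add atoms: none
Why: Carbodiimide/HOBt amide coupling acylates the free-based primary amine much faster than the primary hydroxyl of 2, and the α-stereocentre is safe because the amino ester is the nucleophile and not the activated partner.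

**Step 2**
Reactants: 3 methyl (S)-2-(6-hydroxyhexanamido)pent-4-enoate
Product: 4 methyl (S)-2-(6-oxohexanamido)pent-4-enoate
Conditions: Dess–Martin periodinane, NaHCO3, CH2Cl2, 0 °C to rt
Reagents that add atoms: none
Why: Dess–Martin oxidation converts the primary alcohol into the aldehyde under buffered, non-epimerizing conditions that leave the terminal alkene and the secondary amide untouched.

**Step 3**
Reactants: 4 methyl (S)-2-(6-oxohexanamido)pent-4-enoate
Product: 6 ring A enamide methyl (S)-2-(2-oxo-2,3,4,5-tetrahydro-1H-azepin-1-yl)pent-4-enoate, via cyclic N-acyl hemiaminal 5 (not isolated)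
Conditions: camphorsulfonic acid (cat.), toluene (high dilution), reflux, Dean–Stark
Reagents that add atoms: none
Why: Acid-catalysed intramolecular amide–aldehyde condensation (hemiaminal 5, then loss of water through the N-acyliminium ion) should give the endocyclic enamide, which in a seven-membered ring can only be (Z), with dilution and azeotropic water removal driving the slow seven-ring closure.

**Step 4**
Reactants: 6 ring A enamide; 7 hex-1-en-3-one
Product: 8 methyl (2S,4E)-6-oxo-2-(2-oxo-2,3,4,5-tetrahydro-1H-azepin-1-yl)non-4-enoate
Conditions: second-generation Hoveyda–Grubbs catalyst RuCl2(=CH-C6H4-2-Oi-Pr)(H2IMes) (cat.), excess 7, CH2Cl2, 40 °C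
Reagents that add atoms: none
Why: Olefin cross-metathesis of the terminal allyl group with the electron-poor vinyl ketone is (E)-selective and should outrun any engagement of the 1,2-disubstituted, amide-deactivated enamide C=C.

**Step 5**
Reactants: 8 enone
Product: 9 methyl (2S,4E,6Z)-6-[(tert-butyldimethylsilyl)oxy]-2-(2-oxo-2,3,4,5-tetrahydro-1H-azepin-1-yl)nona-4,6-dienoate
Conditions: TBSOTf, Et3N, CH2Cl2, −78 to 0 °C (TBSOTf added last)
Reagents that add atoms: tert-butyldimethylsilyl trifluoromethanesulfonate, CC(C)(C)[Si](C)(C)OS(=O)(=O)C(F)(F)F
Why: Soft enolization (silyl triflate/amine) of the enone at its α′-methylene should give the cross-conjugated 2-silyloxy diene with the thermodynamically preferred (Z)-enol ether geometry, which places the ethyl group "outside" as the cycloaddition requires.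

**Step 6**
Reactants: 9 silyloxy diene enamide
Product: 10 tricyclic adduct (lactam C5=O, C3 CO2Me, C10 ethyl, C11(OTBS)=C12; H9/H9a cis, H9a/H1 trans, H9/H10 trans, CO2Me cis to H9a)
Conditions: toluene (0.01 M), BHT (cat.), silylated sealed tube, 180 °C
Reagents that add atoms: none
Why: Thermal, concerted but asynchronous intramolecular [4+2] cycloaddition of the (4E,6Z)-2-silyloxy diene C10=C11–C12=C1 onto the endocyclic (Z)-enamide C9=C9a, the closest known type being the intramolecular Diels–Alder reaction of N-tethered enamides with dienes (hydroindole synthesis), here with a 2-silyloxy diene. Ring C closes in the [4+2] mode through the new bonds C9–C10 and C1–C9a, and ring B closes in the same event as the five-membered ring spanned by the three-atom tether C2–C3–N4 (1,3,8-nonatriene-type closure). C9 and C9a become cis because the dienophile is a ring (Z)-alkene, and the C10 ethyl group and the C1–C2 bond end on the face of H9 and H9a because both sit "outside" on the diene, as fixed by the (Z)-enol ether and the (E)-alkene. The trans B/C fusion (H1 anti to H9a) needs the transition state in which ring A points away from the diene so that only H9 and H9a lie beneath it, which should be favoured because the alternative presses C8 and the lactam nitrogen against C11–OSi and C12. The enamide face is chosen by C3: allylic 1,3-strain keeps H3 in the lactam plane beside the C5 carbonyl, so C2 carries the diene to one face while the ester occupies the other, which places the ester cis to H9a and relays the bought (S) centre into C1, C9, C9a and C10 with the configurations of the target. The selectivities needed are thus trans over cis ring fusion and one enamide face, secured by the exo placement of ring A and by the C3 allylic strain, while dilution, BHT and the silylated vessel protect the silyl dienol ether during the long heating that this electronically unactivated pair will need.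

**Step 7**
Reactants: 10 tricyclic silyl enol ether; 11 ethyl pyruvate
Product: 12 aldol adduct (C11 ketone; C12 bears C(OH)(CH3)CO2Et trans to C2, H12 cis to H9a; both C13 carbinol epimers)
Conditions: TiCl4, CH2Cl2, −78 °C
Reagents that add atoms: none
Why: Mukaiyama aldol addition of the regiodefined silyl enol ether to TiCl4-activated ethyl pyruvate should form the C12–C13 bond on the face anti to the pseudoaxial C10 ethyl group, giving the equatorial (thermodynamically preferred, α-epimerizable) side chain, while the configuration of the tertiary carbinol C13 is of no consequence because step 9 erases it.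

**Step 8**
Reactants: 12 aldol adduct
Product: 14 α-hydroxy-α-methyl lactone (ring D closed; H11 cis to H12), via C11 hydroxy ester 13 (not isolated)
Conditions: NaBH4, MeOH/CH2Cl2, −40 to 0 °C; then pyridinium p-toluenesulfonate (cat.), toluene, 60 °C
Reagents that add atoms: none
Why: Borohydride reduction of the C11 ketone from the face opposite the axial C8 methylene of ring A (1,3-diaxial to the carbonyl) should give the axial C11 alcohol cis to the C12 side chain, which closes the cis-fused γ-lactone by intramolecular transesterification.

**Step 9**
Reactants: 14 α-hydroxy-α-methyl lactone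
Product: 15 α-methylene lactone (C13=CH2)
Conditions: SOCl2, pyridine, CH2Cl2, 0 °C to rt
Reagents that add atoms: none
Why: Dehydration of the tertiary α-hydroxy lactone through its chlorosulfite (E2 with pyridine) removes a methyl hydrogen to give the α-methylene lactone and destroys the unselectively formed C13 carbinol centre; any endocyclic butenolide isomer would be reduced in step 10 from the same face to the same product.

**Step 10**
Reactants: 15 α-methylene lactone
Product: 16 α-methyl lactone lactam methyl ester (H11, H12 and H13 all cis)
Conditions: H2 (1–4 atm), 10% Pd/C, EtOAc, rt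
Reagents that add atoms: none
Why: Heterogeneous hydrogenation should deliver hydrogen to C13 from the exposed convex face of the cis-fused lactone (the face of H11 and H12, the other being screened by ring C and the axial C8 methylene), which sets the C13 methyl cis to C1 as in the target.

**Step 11**
Reactants: 16 α-methyl lactone lactam methyl ester
Product: 18 tetracyclic amino lactone methyl ester, via lactim ether tetrafluoroborate 17 (not isolated)
Conditions: Me3OBF4, CH2Cl2, rt; then NaBH4, MeOH, 0 °C
Reagents that add atoms: trimethyloxonium tetrafluoroborate, C[O+](C)C.F[B-](F)(F)F (its atoms stay only in 17, not in 18)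
Why: O-Methylation of the lactam (the most nucleophilic carbonyl oxygen present) to the lactim ether salt and borohydride reduction of this iminium ether (Borch-type lactam reduction) should convert C5=O into CH2 without touching the γ-lactone or the methyl ester.

**Step 12**
Reactants: 18 tetracyclic amino lactone methyl ester
Product: 20 amino acid lactone hydrochloride, via dilithium hydroxy dicarboxylate 19 (not isolated)
Conditions: LiOH, THF/H2O, rt; then aq. HCl to pH 1, rt, concentrate
Reagents that add atoms: lithium hydroxide, [Li+].[OH-] (oxygen of the new carboxyl group; lithium only in 19); hydrogen chloride, Cl (chloride of salt 20)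
Why: Saponification of the methyl ester also opens ring D to the hydroxy carboxylate 19, but acidification relactonizes the cis-γ-hydroxy acid spontaneously, so that only the C3 ester is unmasked and no stereocentre is touched.

**Step 13**
Reactants: 20 amino acid lactone hydrochloride
Product: 21 S-ethyl thioester at C3
Conditions: EtSH, EDC·HCl, DMAP (cat.), i-Pr2NEt, CH2Cl2, 0 °C to rt
Reagents that add atoms: ethanethiol, CCS
Why: Carbodiimide/DMAP thioesterification of the N,N-dialkyl amino acid, which cannot form an oxazolone and so keeps C3 configurationally safe, gives the thioester needed for ketone synthesis.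

**Step 14**
Reactants: 21 S-ethyl thioester; 22 methyl (R)-3-bromo-2-methylpropanoate
Product: 24 γ-keto ester (C3–C18(=O)–C19H2–C20H(CH3)–CO2Me, C20 S), via organozinc bromide 23 (not isolated)
Conditions: 22, Zn, LiCl, THF, 50 °C; then 21, PdCl2(PPh3)2 (cat.), THF/toluene, rt
Reagents that add atoms: zinc, [Zn] (stays only in 23)
Why: Fukuyama coupling (acylation of an alkylzinc halide by a thioester, catalysed by zerovalent palladium formed in the flask) should join C18 to C19 without over-addition or attack on the lactone, the C20 stereocentre being bought with 22 and configurationally stable in the β-zincio ester 23.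

**Step 15**
Reactants: 24 γ-keto ester
Product: 26 tertiary amine, via C18 hydroxy ester 25 (not isolated)
Conditions: LiBH(s-Bu)3, THF, −78 °C; then AcOH, −78 °C to rt
Reagents that add atoms: none
Why: Felkin–Anh reduction of the α-amino ketone by the bulky hydride (N4 antiperiplanar to the incoming hydride, attack past H3) should give the syn C3–N/C18–O relationship, and the resulting alkoxide lactonizes onto the methyl ester to close the side lactone with cis C18/C20 substituents.

**Step 16**
Reactants: 26 tertiary amine
Product: 27 target
Conditions: mCPBA, CH2Cl2, 0 °C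
Reagents that add atoms: 3-chloroperoxybenzoic acid, OOC(=O)c1cccc(Cl)c1
Why: Peracid N-oxidation of the tertiary amine should occur at the lone pair of the trans-fused A/B invertomer on the face anti to the C3 lactonyl substituent, which fixes the nitrogen configuration of the target.

**Compound list**

1 | L-allylglycine methyl ester hydrochloride | Cl.N[C@@H](CC=C)C(=O)OC | starting material
2 | 6-hydroxyhexanoic acid | OCCCCCC(=O)O | starting material
3 | methyl (S)-2-(6-hydroxyhexanamido)pent-4-enoate | OCCCCCC(=O)N[C@@H](CC=C)C(=O)OC | intermediate
4 | methyl (S)-2-(6-oxohexanamido)pent-4-enoate | O=CCCCCC(=O)N[C@@H](CC=C)C(=O)OC | intermediate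
5 | methyl (2S)-2-(7-hydroxy-2-oxoazepan-1-yl)pent-4-enoate (carbinol epimers, not isolated) | OC1CCCCC(=O)N1[C@@H](CC=C)C(=O)OC | intermediate
6 | methyl (S)-2-(2-oxo-2,3,4,5-tetrahydro-1H-azepin-1-yl)pent-4-enoate (ring A enamide) | O=C1CCCC=CN1[C@@H](CC=C)C(=O)OC | intermediate
7 | hex-1-en-3-one | CCCC(=O)C=C | starting material
8 | methyl (2S,4E)-6-oxo-2-(2-oxo-2,3,4,5-tetrahydro-1H-azepin-1-yl)non-4-enoate | O=C1CCCC=CN1[C@@H](C/C=C/C(=O)CCC)C(=O)OC | intermediate
9 | methyl (2S,4E,6Z)-6-[(tert-butyldimethylsilyl)oxy]-2-(2-oxo-2,3,4,5-tetrahydro-1H-azepin-1-yl)nona-4,6-dienoate | O=C1CCCC=CN1[C@@H](C/C=C/C(O[Si](C)(C)C(C)(C)C)=C/CC)C(=O)OC | intermediate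
10 | tricyclic Diels–Alder adduct (rings A, B, C; C11 TBS enol ether) | CC[C@@H]1[C@H]2CCCC(=O)N3[C@H]2[C@H](C[C@H]3C(=O)OC)C=C1O[Si](C)(C)C(C)(C)C | intermediate
11 | ethyl pyruvate | CC(=O)C(=O)OCC | starting material
12 | C12 pyruvate aldol adduct (C11 ketone; C13 carbinol epimers) | CC[C@@H]1[C@H]2CCCC(=O)N3[C@H]2[C@H](C[C@H]3C(=O)OC)[C@H](C1=O)C(C)(O)C(=O)OCC | intermediate
13 | C11 hydroxy ester (not isolated) | CC[C@@H]1[C@H]2CCCC(=O)N3[C@H]2[C@H](C[C@H]3C(=O)OC)[C@H]([C@H]1O)C(C)(O)C(=O)OCC | intermediate
14 | α-hydroxy-α-methyl lactone (ring D closed) | CC[C@@H]1[C@H]2CCCC(=O)N3[C@H]2[C@H](C[C@H]3C(=O)OC)[C@@H]2[C@H]1OC(=O)C2(C)O | intermediate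
15 | α-methylene lactone | CC[C@@H]1[C@H]2CCCC(=O)N3[C@H]2[C@H](C[C@H]3C(=O)OC)[C@@H]2[C@H]1OC(=O)C2=C | intermediate
16 | α-methyl lactone lactam methyl ester | CC[C@@H]1[C@H]2CCCC(=O)N3[C@H]2[C@H](C[C@H]3C(=O)OC)[C@@H]2[C@H]1OC(=O)[C@@H]2C | intermediate
17 | lactim ether tetrafluoroborate (not isolated) | CC[C@@H]1[C@H]2CCCC(OC)=[N+]3[C@H]2[C@H](C[C@H]3C(=O)OC)[C@@H]2[C@H]1OC(=O)[C@@H]2C.F[B-](F)(F)F | intermediate
18 | tetracyclic amino lactone methyl ester | CC[C@@H]1[C@H]2CCCCN3[C@H]2[C@H](C[C@H]3C(=O)OC)[C@@H]2[C@H]1OC(=O)[C@@H]2C | intermediate
19 | dilithium hydroxy dicarboxylate (not isolated) | CC[C@@H]1[C@H]2CCCCN3[C@H]2[C@H](C[C@H]3C(=O)[O-])[C@H]([C@H]1O)[C@@H](C)C(=O)[O-].[Li+].[Li+] | intermediate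
20 | amino acid lactone hydrochloride | CC[C@@H]1[C@H]2CCCCN3[C@H]2[C@H](C[C@H]3C(=O)O)[C@@H]2[C@H]1OC(=O)[C@@H]2C.Cl | intermediate
21 | S-ethyl thioester | CC[C@@H]1[C@H]2CCCCN3[C@H]2[C@H](C[C@H]3C(=O)SCC)[C@@H]2[C@H]1OC(=O)[C@@H]2C | intermediate
22 | methyl (R)-3-bromo-2-methylpropanoate | BrC[C@H](C)C(=O)OC | starting material
23 | (R)-(3-methoxy-2-methyl-3-oxopropyl)zinc bromide (not isolated) | Br[Zn]C[C@H](C)C(=O)OC | intermediate
24 | γ-keto ester | CC[C@@H]1[C@H]2CCCCN3[C@H]2[C@H](C[C@H]3C(=O)C[C@H](C)C(=O)OC)[C@@H]2[C@H]1OC(=O)[C@@H]2C | intermediate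
25 | C18 hydroxy ester (not isolated) | CC[C@@H]1[C@H]2CCCCN3[C@H]2[C@H](C[C@H]3[C@@H](O)C[C@H](C)C(=O)OC)[C@@H]2[C@H]1OC(=O)[C@@H]2C | intermediate
26 | tertiary amine | CC[C@@H]1[C@H]2CCCCN3[C@H]2[C@H](C[C@H]3[C@@H]2C[C@H](C)C(=O)O2)[C@@H]2[C@H]1OC(=O)[C@@H]2C | intermediate
27 | target | CC[C@@H]1[C@H]2CCCC[N@@+]3([O-])[C@H]2[C@H](C[C@H]3[C@@H]2C[C@H](C)C(=O)O2)[C@@H]2[C@H]1OC(=O)[C@@H]2C | target

**Step count and risks**

Total step count: 16. Longest linear sequence: 16 steps (1 to 27).

Steps most likely to fail:

1. Step 6. The cycloaddition may be too slow for the thermal lifetime of the silyl dienol ether, since both partners are electron-rich, or closure through the cis-fused B/C transition state may compete. The fallback is a polarity-matched intermolecular Diels–Alder reaction followed by an intramolecular azido-Schmidt ring expansion, so that ring A is made by ring expansion instead of being brought in. It sets out from 1 and returns at 12. Diazo transfer (imidazole-1-sulfonyl azide hydrogen sulfate, K2CO3, cat. CuSO4·5H2O, MeOH) would give methyl (S)-2-azidopent-4-enoate F1 with retention. Cross-metathesis with 7 as in step 4 would give the azido enone F2, and TBSOTf/Et3N would give the azido silyloxy diene F3. With cyclohex-2-enone and SnCl4 in CH2Cl2 (−78 °C to rt), F3 should undergo the Lewis-acid-promoted exo Diels–Alder reaction to the cis-fused azido octalone F4, which is not isolated. The azide then adds to the activated ketone and the azidohydrin rearranges with migration of C9a (retention) and loss of N2; the silyl enol ether is cleaved on work-up, giving the keto lactam F5. Kinetic enolization of F5 toward the C12 methylene (LiN(SiMe3)2, THF, −78 °C) and aldol addition to 11 returns to the route at 12. Two weaknesses are expected: C3 is remote from the intermolecular cycloaddition and would not steer its facial course, so the diastereomer carrying the mirror-image tricycle would have to be separated; and the α-ester makes the azide a weaker nucleophile than a simple alkyl azide.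

2. Step 3. Intermolecular aldol or aminal condensation of aldehyde 4 may outrun the entropically disfavoured seven-membered ring closure. The fallback makes the N–C9a bond by copper-catalysed intramolecular N-vinylation instead of condensation. It sets out from 1 and returns at 6. Hex-5-ynoic acid would be iodinated (N-iodosuccinimide, cat. AgNO3, acetone) to 6-iodohex-5-ynoic acid F6 and reduced with diimide (2-nitrobenzenesulfonohydrazide, Et3N) to (Z)-6-iodohex-5-enoic acid F7. Coupling with 1 as in step 1 would give methyl (S)-2-[(Z)-6-iodohex-5-enamido]pent-4-enoate F8. CuI, N,N′-dimethylethylenediamine and Cs2CO3 in THF at 70 °C should then close ring A to 6 with retention of the (Z) geometry.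

3. Step 9. Elimination may run into the ring (loss of H12, giving the endocyclic butenolide and erasing C12), or chloride substitution may replace elimination; either would undermine the face control of step 10. The fallback uses reductive C–O cleavage and kinetic protonation instead of elimination and hydrogenation. It sets out from 14 and returns at 16. Acetylation (Ac2O, DMAP, Et3N) would give the tertiary α-acetoxy lactone F9. SmI2 (THF/HMPA, t-BuOH, −78 °C) should expel acetate to the samarium enolate, which is protonated at C13 from the same exposed face that hydrogen would use, giving 16 directly and bypassing steps 9 and 10.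

**Further compounds**

F1 | step 6 | methyl (S)-2-azidopent-4-enoate | [N-]=[N+]=N[C@@H](CC=C)C(=O)OC
F2 | step 6 | methyl (2S,4E)-2-azido-6-oxonon-4-enoate | [N-]=[N+]=N[C@@H](C/C=C/C(=O)CCC)C(=O)OC
F3 | step 6 | methyl (2S,4E,6Z)-2-azido-6-[(tert-butyldimethylsilyl)oxy]nona-4,6-dienoate | [N-]=[N+]=N[C@@H](C/C=C/C(O[Si](C)(C)C(C)(C)C)=C/CC)C(=O)OC
F4 | step 6 | exo Diels–Alder adduct, cis-fused azido octalone silyl enol ether (not isolated) | CC[C@@H]1[C@H]2CCCC(=O)[C@H]2[C@H](C[C@H](N=[N+]=[N-])C(=O)OC)C=C1O[Si](C)(C)C(C)(C)C
F5 | step 6 | tricyclic keto lactam (C11 ketone, C5 lactam, C3 CO2Me) | CC[C@@H]1[C@H]2CCCC(=O)N3[C@H]2[C@H](C[C@H]3C(=O)OC)CC1=O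
F6 | step 3 | 6-iodohex-5-ynoic acid | OC(=O)CCCC#CI
F7 | step 3 | (Z)-6-iodohex-5-enoic acid | OC(=O)CCC/C=C\I
F8 | step 3 | methyl (S)-2-[(Z)-6-iodohex-5-enamido]pent-4-enoate | I/C=C\CCCC(=O)N[C@@H](CC=C)C(=O)OC
F9 | step 9 | tertiary α-acetoxy-α-methyl lactone (acetate of 14) | CC[C@@H]1[C@H]2CCCC(=O)N3[C@H]2[C@H](C[C@H]3C(=O)OC)[C@@H]2[C@H]1OC(=O)C2(C)OC(C)=O
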